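**Retrosynthetic overview** (chain atoms numbered C1–C15; in the product ring C6–O–C12)
1. C13–Br comes from an invertive Appel bromination and C10–OAc from acylation. The oxocane (second ring) comes from ring expansion of a 2,5-trans-tetrahydrofuran: its oxygen opens a (12S,13S)-epoxide to a bicyclic oxonium ion, which chloride opens at C9.
2. The tetrahydrofuran (first ring) and both epoxides come from one double Shi epoxidation of a (9E,12E)-diene syn-chlorohydrin; the C6–OH opens the 9,10-epoxide 5-exo.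
3. The C15 chain comes from a lactol aldehyde by a Z-selective Peterson enyne olefination (C3=C4) and a Takai–Utimoto E-olefination (C9=C10).
4. The lactol aldehyde comes from ozonolysis of (1S,6S)-6-chlorocyclohex-3-en-1-ol, made by catalytic enantioselective chloride opening of meso-4,5-epoxycyclohexene (key step), itself from benzene by Birch reduction.

Assumption: the (S)-bisphosphine dioxide in step 3 is taken to give the (1S,6S)-chlorohydrin; if the sense is opposite, its enantiomer is used.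

**Step 1**
Reactants: 1 benzene
Product: 2 cyclohexa-1,4-diene
Conditions: Li, NH3(l), EtOH, Et2O, −78 to −33 °C
Reagents that add atoms: none
Why: Birch reduction, in which stepwise electron transfer and protonation give the unconjugated 1,4-diene and no stereocentre is formed.

**Step 2**
Reactants: 2 cyclohexa-1,4-diene
Product: 3 (1R,6S)-7-oxabicyclo[4.1.0]hept-3-ene
Conditions: mCPBA (1.0 equiv), CH2Cl2, 0 °C
Reagents that add atoms: mCPBA, OOC(=O)c1cccc(Cl)c1
Why: Prilezhaev epoxidation with one equivalent of peracid converts one of the two equivalent alkenes into the cis-fused epoxide, which is meso.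

**Step 3**
Reactants: 3 (1R,6S)-7-oxabicyclo[4.1.0]hept-3-ene
Product: 5 (1S,6S)-6-chlorocyclohex-3-en-1-ol, via trichlorosilyl ether 4 (not isolated)
Conditions: SiCl4 (1.2 equiv), (S)-2,2′-bis(diphenylphosphoryl)-1,1′-binaphthyl (10 mol %), i-Pr2NEt, CH2Cl2, −78 °C; aq. NaHCO3
Reagents that add atoms: silicon tetrachloride, Cl[Si](Cl)(Cl)Cl
Why: Lewis-base-catalysed enantioselective ring opening of a meso-epoxide (Denmark–Nakajima type desymmetrisation), in which the chiral phosphine-oxide-bound chlorosilyl cation activates the epoxide and chloride attacks one enantiotopic carbon with inversion, setting C6 (S, carbinol) and C7 (S, chloride) together as the trans chlorohydrin.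

**Step 4**
Reactants: 5 (1S,6S)-6-chlorocyclohex-3-en-1-ol
Product: 8 2-[(2S,3S)-3-chloro-5-hydroxyoxolan-2-yl]acetaldehyde, via ozonide 6 (not isolated), via hydroxy dialdehyde 7 (not isolated)
Conditions: O3, CH2Cl2, −78 °C; PPh3, −78 to 20 °C
Reagents that add atoms: ozone, [O-][O+]=O
Why: ozonolysis with reductive work-up cleaves the C4=C9 alkene, and the C6 hydroxyl closes onto the C9 aldehyde as a five-membered lactol, which differentiates the two aldehydes without touching C6 or C7.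

**Step 5**
Reactants: 8 2-[(2S,3S)-3-chloro-5-hydroxyoxolan-2-yl]acetaldehyde; 9 1,3-bis(triisopropylsilyl)propyne
Product: 12 (4S,5S)-4-chloro-5-[(2Z)-5-(triisopropylsilyl)pent-2-en-4-yn-1-yl]oxolan-2-ol, via lithiated propyne 10 (not isolated), via silyl alkoxide adduct 11 (not isolated)
Conditions: 9, n-BuLi, THF, −78 °C (2.2 equiv of 10); 8, −78 to −20 °C; aq. NH4Cl
Reagents that add atoms: none
Why: Corey–Rücker Peterson olefination, in which one equivalent of 10 holds the lactol as its lithium lactolate, the second adds to the free C4 aldehyde, and syn-elimination of silanolate from the favoured adduct gives the Z-enyne.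

**Step 6**
Reactants: 13 (2E)-1-bromopent-2-ene; 14 diiodomethane
Product: 16 (3E)-1,1-diiodohex-3-ene, via diiodomethylsodium 15 (not isolated)
Conditions: NaN(SiMe3)2, THF–Et2O, −78 °C, dark; 13, −78 to 0 °C
Reagents that add atoms: none
Why: SN2 alkylation of the diiodomethyl anion at the primary allylic carbon, with the E alkene untouched.

**Step 7**
Reactants: 12 (4S,5S)-4-chloro-5-[(2Z)-5-(triisopropylsilyl)pent-2-en-4-yn-1-yl]oxolan-2-ol; 16 (3E)-1,1-diiodohex-3-ene
Product: 18 (3Z,6S,7S,9E,12E)-7-chloro-1-(triisopropylsilyl)pentadeca-3,9,12-trien-1-yn-6-ol, via geminal dichromium reagent 17 (not isolated)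
Conditions: CrCl2 (8 equiv), DMF, THF, 20 °C
Reagents that add atoms: none
Why: Takai–Utimoto alkylidenation, in which the geminal dichromium reagent made by divalent chromium reacts with the aldehyde released from the lactol under non-basic conditions (so the chlorohydrin does not close to an epoxide and the β-chloride is not eliminated) and gives the E alkene at C9=C10.

**Step 8**
Reactants: 18 (3Z,6S,7S,9E,12E)-7-chloro-1-(triisopropylsilyl)pentadeca-3,9,12-trien-1-yn-6-ol
Product: 20 (1S)-1-{(2R,4S,5S)-4-chloro-5-[(2Z)-5-(triisopropylsilyl)pent-2-en-4-yn-1-yl]oxolan-2-yl}-2-[(2S,3S)-3-ethyloxiran-2-yl]ethan-1-ol, via bis-epoxide 19 (not isolated)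
Conditions: 1,2:4,5-di-O-isopropylidene-β-L-erythro-2,3-hexodiulo-2,6-pyranose (0.6 equiv), KHSO5 (Oxone), K2CO3, borate buffer pH 9.3, MeCN–CH2(OMe)2, −5 °C; camphor-10-sulfonic acid (5 mol %), CH2Cl2, 0 °C
Reagents that add atoms: potassium peroxymonosulfate, [K+].[O-]S(=O)(=O)OO
Why: Shi asymmetric epoxidation, in which the dioxirane of the L-fructose-derived ketone epoxidises both trans alkenes under reagent control to the (9S,10S) and (12S,13S) epoxides (the Z-enyne alkene is slower, and the lowered pH spares the chlorohydrin), after which acid-catalysed 5-exo opening of the 9,10-epoxide by the C6 hydroxyl with inversion at C9 gives the 2,5-trans tetrahydrofuran (C9 R) and the C10 (S) carbinol.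

**Step 9**
Reactants: 20 (1S)-1-{(2R,4S,5S)-4-chloro-5-[(2Z)-5-(triisopropylsilyl)pent-2-en-4-yn-1-yl]oxolan-2-yl}-2-[(2S,3S)-3-ethyloxiran-2-yl]ethan-1-ol
Product: 24 (2R,4S,5S,7S,8S)-2-[(1S)-1-(tert-butyldimethylsilyloxy)propyl]-5,7-dichloro-8-[(2Z)-5-(triisopropylsilyl)pent-2-en-4-yn-1-yl]oxocan-4-ol, via trimethylsilyl ether 21 (not isolated), via oxonium triflate 22 (not isolated), via bis-silyl oxocane 23 (not isolated)
Conditions: Me3SiOTf (1.0 equiv), 2,6-di-tert-butyl-4-methylpyridine, CH2Cl2, −78 °C; t-BuMe2SiOTf (1.2 equiv), −78 °C; n-Bu4NCl (3 equiv), −78 to −30 °C; citric acid, MeOH, 0 °C; aq. NaHCO3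
Reagents that add atoms: tert-butyldimethylsilyl triflate, CC(C)(C)[Si](C)(C)OS(=O)(=O)C(F)(F)F; tetrabutylammonium chloride, CCCC[N+](CCCC)(CCCC)CCCC.[Cl-]
Why: Proposed new method: silyl triflate activation of the epoxide lets the tetrahydrofuran oxygen open it 5-exo at C12 with inversion (sets C12 R) to a bicyclic trialkyloxonium ion, and chloride added afterwards cleaves the ring-fusion C9–O bond by SN2 with inversion (sets C9 S) to give the oxocane, attack at C6 being retarded by the vicinal chloride and at C12 by the bulky anti-periplanar silyloxy group while the small, non-participating trimethylsilyl ether keeps the C10 oxygen from capturing C9; the closest known reactions are the bromonium-triggered ring expansion of tetrahydrofurans to oxocanes through the same type of oxonium ion (Et2SBr·SbCl5Br chemistry) and halide opening of Laurencia-type oxonium ions.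

**Step 10**
Reactants: 24 (2R,4S,5S,7S,8S)-2-[(1S)-1-(tert-butyldimethylsilyloxy)propyl]-5,7-dichloro-8-[(2Z)-5-(triisopropylsilyl)pent-2-en-4-yn-1-yl]oxocan-4-ol
Product: 25 (2R,4S,5S,7S,8S)-2-[(1S)-1-(tert-butyldimethylsilyloxy)propyl]-5,7-dichloro-8-[(2Z)-5-(triisopropylsilyl)pent-2-en-4-yn-1-yl]oxocan-4-yl acetate
Conditions: Ac2O, pyridine, 4-(dimethylamino)pyridine (cat.), CH2Cl2, 20 °C
Reagents that add atoms: acetic anhydride, CC(=O)OC(C)=O
Why: nucleophile-catalysed O-acylation of the only free hydroxyl (C10), with no change at any stereocentre.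

**Step 11**
Reactants: 25 (2R,4S,5S,7S,8S)-2-[(1S)-1-(tert-butyldimethylsilyloxy)propyl]-5,7-dichloro-8-[(2Z)-5-(triisopropylsilyl)pent-2-en-4-yn-1-yl]oxocan-4-yl acetate
Product: 26 (2R,4S,5S,7S,8S)-5,7-dichloro-2-[(1S)-1-hydroxypropyl]-8-[(2Z)-pent-2-en-4-yn-1-yl]oxocan-4-yl acetate
Conditions: n-Bu4NF, AcOH, THF, 0 to 20 °C
Reagents that add atoms: none
Why: fluoride-mediated desilylation cleaves both the O–Si bond at C13 and the alkynyl C–Si bond, with acetic acid buffering so that the acetate and the chlorides survive.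

**Step 12**
Reactants: 26 (2R,4S,5S,7S,8S)-5,7-dichloro-2-[(1S)-1-hydroxypropyl]-8-[(2Z)-pent-2-en-4-yn-1-yl]oxocan-4-yl acetate
Product: 27 (2R,4S,5S,7S,8S)-2-[(1R)-1-bromopropyl]-5,7-dichloro-8-[(2Z)-pent-2-en-4-yn-1-yl]oxocan-4-yl acetate
Conditions: CBr4, P(n-C8H17)3, toluene, 70 °C
Reagents that add atoms: carbon tetrabromide, BrC(Br)(Br)Br
Why: Appel bromination, in which bromide displaces the alkoxyphosphonium group by SN2 with inversion and so converts the (13S)-alcohol into the (13R)-bromide.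

**Compound list**
1 | benzene | c1ccccc1 | starting material
2 | cyclohexa-1,4-diene | C1=CCC=CC1 | intermediate
3 | (1R,6S)-7-oxabicyclo[4.1.0]hept-3-ene (meso) | C1=CC[C@H]2O[C@H]2C1 | intermediate
4 | trichloro{[(1S,6S)-6-chlorocyclohex-3-en-1-yl]oxy}silane | Cl[Si](Cl)(Cl)O[C@H]1CC=CC[C@@H]1Cl | intermediate
5 | (1S,6S)-6-chlorocyclohex-3-en-1-ol | O[C@H]1CC=CC[C@@H]1Cl | intermediate
6 | (3S,4S)-4-chloro-7,8,9-trioxabicyclo[4.2.1]nonan-3-ol (ozonide) | O[C@H]1CC2OOC(O2)C[C@@H]1Cl | intermediate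
7 | (3S,4S)-3-chloro-4-hydroxyhexanedial | O=CC[C@H](O)[C@@H](Cl)CC=O | intermediate
8 | 2-[(2S,3S)-3-chloro-5-hydroxyoxolan-2-yl]acetaldehyde (anomer mixture) | O=CC[C@@H]1OC(O)C[C@@H]1Cl | intermediate
9 | 1,3-bis(triisopropylsilyl)propyne | CC(C)[Si](C(C)C)(C(C)C)C#CC[Si](C(C)C)(C(C)C)C(C)C | starting material
10 | [1,3-bis(triisopropylsilyl)prop-2-yn-1-yl]lithium | CC(C)[Si](C(C)C)(C(C)C)C#CC([Li])[Si](C(C)C)(C(C)C)C(C)C | intermediate
11 | dilithium (4S,5S)-4-chloro-5-[2-oxido-3,5-bis(triisopropylsilyl)pent-4-yn-1-yl]oxolan-2-olate | [Li+].[Li+].CC(C)[Si](C(C)C)(C(C)C)C#CC([Si](C(C)C)(C(C)C)C(C)C)C([O-])C[C@@H]1OC([O-])C[C@@H]1Cl | intermediate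
12 | (4S,5S)-4-chloro-5-[(2Z)-5-(triisopropylsilyl)pent-2-en-4-yn-1-yl]oxolan-2-ol | CC(C)[Si](C(C)C)(C(C)C)C#C/C=C\C[C@@H]1OC(O)C[C@@H]1Cl | intermediate
13 | (2E)-1-bromopent-2-ene | CC/C=C/CBr | starting material
14 | diiodomethane | ICI | starting material
15 | (diiodomethyl)sodium | [Na+].[CH-](I)I | intermediate
16 | (3E)-1,1-diiodohex-3-ene | CC/C=C/CC(I)I | intermediate
17 | [(3E)-hex-3-ene-1,1-diyl]bis(dichlorochromium) | CC/C=C/CC([Cr](Cl)Cl)[Cr](Cl)Cl | intermediate
18 | (3Z,6S,7S,9E,12E)-7-chloro-1-(triisopropylsilyl)pentadeca-3,9,12-trien-1-yn-6-ol | CC(C)[Si](C(C)C)(C(C)C)C#C/C=C\C[C@H](O)[C@@H](Cl)C/C=C/C/C=C/CC | intermediate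
19 | (3Z,6S,7S,9S,10S,12S,13S)-7-chloro-9,10:12,13-diepoxy-1-(triisopropylsilyl)pentadec-3-en-1-yn-6-ol | CC(C)[Si](C(C)C)(C(C)C)C#C/C=C\C[C@H](O)[C@@H](Cl)C[C@@H]1O[C@H]1C[C@@H]2O[C@H]2CC | intermediate
20 | (1S)-1-{(2R,4S,5S)-4-chloro-5-[(2Z)-5-(triisopropylsilyl)pent-2-en-4-yn-1-yl]oxolan-2-yl}-2-[(2S,3S)-3-ethyloxiran-2-yl]ethan-1-ol | CC(C)[Si](C(C)C)(C(C)C)C#C/C=C\C[C@@H]1O[C@H](C[C@@H]1Cl)[C@@H](O)C[C@@H]2O[C@H]2CC | intermediate
21 | trimethylsilyl ether of 20 at the C10 hydroxyl | CC(C)[Si](C(C)C)(C(C)C)C#C/C=C\C[C@@H]1O[C@H](C[C@@H]1Cl)[C@@H](O[Si](C)(C)C)C[C@@H]2O[C@H]2CC | intermediate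
22 | (2S,3S,5R,6S,8R)-8-[(1S)-1-(tert-butyldimethylsilyloxy)propyl]-3-chloro-2-[(2Z)-5-(triisopropylsilyl)pent-2-en-4-yn-1-yl]-6-(trimethylsilyloxy)-1-oxoniabicyclo[3.3.0]octane triflate | CC(C)[Si](C(C)C)(C(C)C)C#C/C=C\C[C@@H]1[O+]2[C@@H]([C@@H](O[Si](C)(C)C(C)(C)C)CC)C[C@H](O[Si](C)(C)C)[C@H]2C[C@@H]1Cl.[O-]S(=O)(=O)C(F)(F)F | intermediate
23 | (2R,4S,5S,7S,8S)-2-[(1S)-1-(tert-butyldimethylsilyloxy)propyl]-5,7-dichloro-8-[(2Z)-5-(triisopropylsilyl)pent-2-en-4-yn-1-yl]-4-(trimethylsilyloxy)oxocane | CC(C)[Si](C(C)C)(C(C)C)C#C/C=C\C[C@@H]1O[C@@H]([C@@H](O[Si](C)(C)C(C)(C)C)CC)C[C@H](O[Si](C)(C)C)[C@@H](Cl)C[C@@H]1Cl | intermediate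
24 | (2R,4S,5S,7S,8S)-2-[(1S)-1-(tert-butyldimethylsilyloxy)propyl]-5,7-dichloro-8-[(2Z)-5-(triisopropylsilyl)pent-2-en-4-yn-1-yl]oxocan-4-ol | CC(C)[Si](C(C)C)(C(C)C)C#C/C=C\C[C@@H]1O[C@@H]([C@@H](O[Si](C)(C)C(C)(C)C)CC)C[C@H](O)[C@@H](Cl)C[C@@H]1Cl | intermediate
25 | (2R,4S,5S,7S,8S)-2-[(1S)-1-(tert-butyldimethylsilyloxy)propyl]-5,7-dichloro-8-[(2Z)-5-(triisopropylsilyl)pent-2-en-4-yn-1-yl]oxocan-4-yl acetate | CC(C)[Si](C(C)C)(C(C)C)C#C/C=C\C[C@@H]1O[C@@H]([C@@H](O[Si](C)(C)C(C)(C)C)CC)C[C@H](OC(C)=O)[C@@H](Cl)C[C@@H]1Cl | intermediate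
26 | (2R,4S,5S,7S,8S)-5,7-dichloro-2-[(1S)-1-hydroxypropyl]-8-[(2Z)-pent-2-en-4-yn-1-yl]oxocan-4-yl acetate | C#C/C=C\C[C@@H]1O[C@@H]([C@@H](O)CC)C[C@H](OC(C)=O)[C@@H](Cl)C[C@@H]1Cl | intermediate
27 | (2R,4S,5S,7S,8S)-2-[(1R)-1-bromopropyl]-5,7-dichloro-8-[(2Z)-pent-2-en-4-yn-1-yl]oxocan-4-yl acetate | C#C/C=C\C[C@@H]1O[C@@H]([C@H](Br)CC)C[C@H](OC(C)=O)[C@@H](Cl)C[C@@H]1Cl | target

**Step count and risks**
Total: 12 steps. Longest linear sequence: 11 steps (steps 1–5 and 7–12, benzene to 27); step 6 is a one-step side branch.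

Step 9 is the most likely to fail. Chloride may open the oxonium ion at C12 or C6 and give tetrahydrofuran chlorohydrins instead of the oxocane. The fallback sets out from 20 and comes back at 24. The free C10 hydroxyl of 20 is treated with TiCl(O-i-Pr)3 in CH2Cl2 at −40 °C, so that the titanium alkoxide chelates and activates the epoxide and, after attack of the ring oxygen at C12, hands a chloride ligand to the adjacent C9 through a five-membered transition state. This gives (2R,4S,5S,7S,8S)-5,7-dichloro-2-[(1S)-1-hydroxypropyl]-8-[(2Z)-5-(triisopropylsilyl)pent-2-en-4-yn-1-yl]oxocan-4-ol F4. Silylation with t-BuMe2SiCl and imidazole, selective for the C13 hydroxyl because the C10 hydroxyl next to the C9 chloride is less nucleophilic, then gives 24.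

Step 3 is the second risk. Aliphatic cyclic meso-epoxides usually give only moderate enantioselectivity in this reaction class. The fallback sets out from 3 and comes back at 5, replacing desymmetrisation by resolution. HCl in Et2O opens 3 to racemic trans-6-chlorocyclohex-3-en-1-ol F1. Burkholderia cepacia lipase with vinyl acetate acetylates the (1R,6R) enantiomer to (1R,6R)-6-chlorocyclohex-3-en-1-yl acetate F2 and leaves 5, which is separated by chromatography.

Step 5 is the third risk. An organolithium is used on an unprotected lactol that carries a base-sensitive β-chloride. The fallback sets out from 8 and comes back at 12, forming the C2–C3 bond by cross-coupling instead. The weakly basic ylide Ph3P=CHI (from (iodomethyl)triphenylphosphonium iodide and NaN(SiMe3)2, THF, −78 °C) converts the free aldehyde of 8 into (4S,5S)-4-chloro-5-[(2Z)-3-iodoprop-2-en-1-yl]oxolan-2-ol F3 (Stork–Zhao olefination). Sonogashira coupling of F3 with (triisopropylsilyl)acetylene (Pd(PPh3)4, CuI, i-Pr2NH) then gives 12.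

**Further compounds**
F1 | step 3 | racemic trans-6-chlorocyclohex-3-en-1-ol | O[C@H]1CC=CC[C@@H]1Cl.O[C@@H]1CC=CC[C@H]1Cl
F2 | step 3 | (1R,6R)-6-chlorocyclohex-3-en-1-yl acetate | CC(=O)O[C@@H]1CC=CC[C@H]1Cl
F3 | step 5 | (4S,5S)-4-chloro-5-[(2Z)-3-iodoprop-2-en-1-yl]oxolan-2-ol | I/C=C\C[C@@H]1OC(O)C[C@@H]1Cl
F4 | step 9 | (2R,4S,5S,7S,8S)-5,7-dichloro-2-[(1S)-1-hydroxypropyl]-8-[(2Z)-5-(triisopropylsilyl)pent-2-en-4-yn-1-yl]oxocan-4-ol | CC(C)[Si](C(C)C)(C(C)C)C#C/C=C\C[C@@H]1O[C@@H]([C@@H](O)CC)C[C@H](O)[C@@H](Cl)C[C@@H]1Cl
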